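The ring O1–O2–C3–C4=C5–C6 is disconnected at the O2–C3 bond. Its C3 peroxyketal is read as a C3=C4 methyl enol ether across which a hydroperoxide oxygen (to C3) and an electrophile (to C4) have been added, and a phenylselanyl group on C4 stands in for the C4=C5 double bond. In one operation, selenium activation of an open-chain hydroperoxide closes the 1,2-dioxane, forms O2–C3 and C4–Se, and sets C3 and C4 from the existing C6 centre. The precursor is a saturated (3R)-hydroperoxy methyl ester with a remote (Z)-methyl enol ether; the hydroperoxide and then the enol ether are unmasked only in the two steps before cyclization.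

Key step: step 13

Remark: ring compounds use the target numbering (O1, O2, C3 = peroxyketal carbon, C4, C5, C6 = carbon bearing CH2CO2Me); open-chain compounds are numbered as docosanoates, so chain C3 becomes ring C6 and chain C6 becomes ring C3.
Remark: the descriptors are 23 (3S,6S), 21 (3S,4R,6S) and 20 (3R,5Z); the R-to-S change at the peroxide carbon between 20 and 21 is a priority change, not an inversion.
Assumption: the addition in step 10 is not expected to control its two new centres; adducts with the like (5S,6S) or (5R,6R) relationship both give the Z enol ether on syn-elimination, are pooled, and are drawn as the (5S,6S) isomer 18.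

Step 1
Reactants: 1 (methoxymethyl)diphenylphosphine oxide; 2 1-bromohexadecane
Product: 4 (1-methoxyheptadecyl)diphenylphosphine oxide (racemic), via lithiated phosphine oxide 3 (not isolated)
Conditions: LiN(iPr)2, THF, −78 °C; then 2, −78 °C → rt
Reagents that add atoms: none
Why: Deprotonation next to phosphoryl and methoxy gives a stabilised carbanion that is alkylated by the primary bromide (SN2 alkylation of a phosphine oxide anion); the new centre is racemic and is erased when 4 is lithiated again.

Step 2
Reactants: 5 3-[(tert-butyldimethylsilyl)oxy]propanal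
Product: 7 (3S)-1-[(tert-butyldimethylsilyl)oxy]hex-5-en-3-ol, via diisopinocampheylborinate ester 6 (not isolated)
Conditions: (−)-Ipc2B(allyl), Et2O, −78 °C; then NaOH, H2O2, H2O, 0 °C → rt
Reagents that add atoms: (−)-B-allyldiisopinocampheylborane, C=CCB([C@@H]1C[C@@H]2C[C@H]([C@H]1C)C2(C)C)[C@@H]1C[C@@H]2C[C@H]([C@H]1C)C2(C)C
Why: Brown allylation through a chair Zimmerman–Traxler transition state, in which the isopinocampheyl groups derived from (+)-α-pinene send the allyl group to the Si face of the aldehyde and so set the (S)-carbinol centre.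

Step 3
Reactants: 7 (3S)-1-[(tert-butyldimethylsilyl)oxy]hex-5-en-3-ol
Product: 8 (3S)-1-[(tert-butyldimethylsilyl)oxy]hex-5-en-3-yl methanesulfonate
Conditions: MsCl, Et3N, CH2Cl2, 0 °C
Reagents that add atoms: methanesulfonyl chloride, CS(=O)(=O)Cl
Why: O-Sulfonylation of the secondary alcohol proceeds with retention at carbon and installs the leaving group for an invertive substitution.

Step 4
Reactants: 8 (3S)-1-[(tert-butyldimethylsilyl)oxy]hex-5-en-3-yl methanesulfonate
Product: 9 tert-butyl{[(3R)-3-hydroperoxyhex-5-en-1-yl]oxy}dimethylsilane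
Conditions: H2O2 (50% aq., large excess), KOH, MeOH, 0 °C → rt
Reagents that add atoms: hydrogen peroxide, OO
Why: SN2 perhydrolysis of the secondary mesylate by the hydroperoxide anion (an alpha-effect nucleophile) with inversion converts the (S)-sulfonate into the (R)-hydroperoxide centre that becomes C6; no ester is present yet, so none can be cleaved or enolised, and the silyl ether and terminal alkene are inert.

Step 5
Reactants: 9 tert-butyl{[(3R)-3-hydroperoxyhex-5-en-1-yl]oxy}dimethylsilane
Product: 10 tert-butyl({(3R)-3-[(2-methoxypropan-2-yl)peroxy]hex-5-en-1-yl}oxy)dimethylsilane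
Conditions: 2-methoxypropene, pyridinium p-toluenesulfonate (cat.), CH2Cl2, 0 °C
Reagents that add atoms: 2-methoxypropene, C=C(C)OC
Why: Acid-catalysed addition of the hydroperoxide O–H to 2-methoxypropene (monoperoxyketal formation) masks the hydroperoxide against the fluoride, phosphine and carbanion used later without touching the stereocentre.

Step 6
Reactants: 10 tert-butyl({(3R)-3-[(2-methoxypropan-2-yl)peroxy]hex-5-en-1-yl}oxy)dimethylsilane
Product: 11 (3R)-3-[(2-methoxypropan-2-yl)peroxy]hex-5-en-1-ol
Conditions: Bu4NF, THF, 0 °C → rt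
Reagents that add atoms: none
Why: Fluoride-mediated desilylation frees the primary alcohol, while the dialkyl peroxyketal has no silicon and is not attacked by fluoride.

Step 7
Reactants: 11 (3R)-3-[(2-methoxypropan-2-yl)peroxy]hex-5-en-1-ol
Product: 13 (3R)-3-[(2-methoxypropan-2-yl)peroxy]hex-5-enoic acid, via aldehyde 12 (not isolated)
Conditions: TEMPO (cat.), NaClO2, NaOCl (cat.), MeCN/KH2PO4–K2HPO4 buffer (pH 6.7), 35 °C
Reagents that add atoms: sodium chlorite (NaClO2), [Na+].[O-]Cl=O
Why: Oxoammonium-catalysed oxidation of the primary alcohol to the aldehyde and chlorite oxidation of that aldehyde to the acid run near neutral pH, which should spare the acid-labile peroxyketal and the terminal alkene.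

Step 8
Reactants: 13 (3R)-3-[(2-methoxypropan-2-yl)peroxy]hex-5-enoic acid
Product: 14 methyl (3R)-3-[(2-methoxypropan-2-yl)peroxy]hex-5-enoate
Conditions: Me3SiCHN2, MeOH/toluene, 0 °C
Reagents that add atoms: (trimethylsilyl)diazomethane, C[Si](C)(C)C=[N+]=[N-]
Why: Diazoalkane O-methylation of the carboxylic acid is neutral, so the β-peroxy ester never meets a base that could expel the peroxide.

Step 9
Reactants: 14 methyl (3R)-3-[(2-methoxypropan-2-yl)peroxy]hex-5-enoate
Product: 16 methyl (3R)-3-[(2-methoxypropan-2-yl)peroxy]-5-oxopentanoate, via ozonide 15 (not isolated)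
Conditions: O3, CH2Cl2, −78 °C; then PPh3, −78 → 0 °C
Reagents that add atoms: ozone, [O-][O+]=O
Why: Ozonolysis of the terminal alkene and phosphine reduction of the ozonide give the aldehyde that becomes C4; a dialkyl peroxyketal is not expected to be reduced by PPh3 at this temperature.

Step 10
Reactants: 4 (1-methoxyheptadecyl)diphenylphosphine oxide; 16 methyl (3R)-3-[(2-methoxypropan-2-yl)peroxy]-5-oxopentanoate
Product: 18 methyl (3R,5S,6S)-6-(diphenylphosphoryl)-5-hydroxy-6-methoxy-3-[(2-methoxypropan-2-yl)peroxy]docosanoate, via lithiated phosphine oxide 17 (not isolated)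
Conditions: 4, LiN(iPr)2, THF, −78 °C; then slow transfer onto 16, THF, −78 °C; aq. NH4Cl at −78 °C; chromatographic separation of the adducts
Reagents that add atoms: none
Why: Horner–Wittig addition of the lithiated phosphine oxide to the aldehyde at −78 °C, where the aldehyde outruns the methyl ester and the lithium alkoxide does not eliminate; the two new centres are not set by the reagent, so the adducts with the like C5/C6 relationship are isolated by chromatography and only these are carried on.

Step 11
Reactants: 18 methyl (3R,5S,6S)-6-(diphenylphosphoryl)-5-hydroxy-6-methoxy-3-[(2-methoxypropan-2-yl)peroxy]docosanoate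
Product: 19 methyl (3R,5S,6S)-6-(diphenylphosphoryl)-3-hydroperoxy-5-hydroxy-6-methoxydocosanoate
Conditions: AcOH/THF/H2O (4:2:1), rt
Reagents that add atoms: none
Why: Mild acid hydrolysis of the monoperoxyketal releases the hydroperoxide while the enol ether is still masked as an acid-stable β-hydroxy phosphine oxide, so acid and enol ether never meet.

Step 12
Reactants: 19 methyl (3R,5S,6S)-6-(diphenylphosphoryl)-3-hydroperoxy-5-hydroxy-6-methoxydocosanoate
Product: 20 methyl (3R,5Z)-3-hydroperoxy-6-methoxydocos-5-enoate
Conditions: KN(SiMe3)2 (2.1 equiv), THF, −78 → 0 °C; then KH2PO4/K2HPO4 buffer (pH 7), cold; used at once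
Reagents that add atoms: none
Why: Horner–Wittig elimination, in which the potassium alkoxide closes onto phosphorus and diphenylphosphinate leaves by stereospecific syn-elimination, so the (5S,6S) adduct should give only the Z enol ether; the first equivalent of base turns the hydroperoxide into its potassium salt, which cannot be expelled by β-elimination.

Step 13
Reactants: 20 methyl (3R,5Z)-3-hydroperoxy-6-methoxydocos-5-enoate
Product: 21 methyl 2-[(3S,4R,6S)-3-hexadecyl-3-methoxy-4-(phenylselanyl)-1,2-dioxan-6-yl]acetate
Conditions: PhSeBr (1.1 equiv), 2,6-di-tert-butylpyridine, CH2Cl2, −78 °C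
Reagents that add atoms: benzeneselenenyl bromide, Br[Se]c1ccccc1
Why: PhSe+ adds to C4 of the electron-rich enol ether to give a seleniranium/β-selanyl oxocarbenium ion centred on C3, which the terminal hydroperoxide oxygen O2 captures from the face opposite selenium, forming O2–C3 and C4–Se. The closest known reactions are electrophile-induced cyclisations of unsaturated hydroperoxides and alkoxyselenation of enol ethers. The 1,2-dioxane ring closes in the 6-endo-trig mode. C4 is set relative to C3 by anti addition across the Z double bond, and both are set relative to C6 by a chair transition state in which the CH2CO2Me arm, the hexadecyl chain and selenium are equatorial and the methoxy group is axial. The step needs 6-endo rather than 5-exo regioselectivity, secured by the methoxy group that localises the positive charge on C3, and face selectivity on the enol ether, secured by the preset C6 centre and the Z geometry; the hindered pyridine traps HBr so that no selenium-free, proton-catalysed closure or epimerisation at C3 should occur.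

Step 14
Reactants: 21 methyl 2-[(3S,4R,6S)-3-hexadecyl-3-methoxy-4-(phenylselanyl)-1,2-dioxan-6-yl]acetate
Product: 23 6-epi-chondrillin, methyl 2-[(3S,6S)-3-hexadecyl-3-methoxy-3,6-dihydro-1,2-dioxin-6-yl]acetate, via selenoxide 22 (not isolated)
Conditions: mCPBA (1.05 equiv), CH2Cl2, −78 °C; then pyridine, −78 °C → rt
Reagents that add atoms: none
Why: Chemoselective oxidation of the selenide to the selenoxide and its syn-elimination on warming; C3 is quaternary, so only a C5 hydrogen can be removed and the C4=C5 bond results, the oxygen delivered to selenium leaving as PhSeOH and C3 and C6 staying untouched.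

Compound list
1 | (methoxymethyl)diphenylphosphine oxide | COCP(=O)(c1ccccc1)c1ccccc1 | starting material
2 | 1-bromohexadecane | CCCCCCCCCCCCCCCCBr | starting material
3 | [lithio(methoxy)methyl]diphenylphosphine oxide (not isolated) | [Li]C(OC)P(=O)(c1ccccc1)c1ccccc1 | intermediate
4 | (1-methoxyheptadecyl)diphenylphosphine oxide (racemic) | CCCCCCCCCCCCCCCCC(OC)P(=O)(c1ccccc1)c1ccccc1 | intermediate
5 | 3-[(tert-butyldimethylsilyl)oxy]propanal | CC(C)(C)[Si](C)(C)OCCC=O | starting material
6 | (3S)-1-[(tert-butyldimethylsilyl)oxy]hex-5-en-3-yl diisopinocampheylborinate (not isolated) | C=CC[C@@H](CCO[Si](C)(C)C(C)(C)C)OB([C@@H]1C[C@@H]2C[C@H]([C@H]1C)C2(C)C)[C@@H]1C[C@@H]2C[C@H]([C@H]1C)C2(C)C | intermediate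
7 | (3S)-1-[(tert-butyldimethylsilyl)oxy]hex-5-en-3-ol | C=CC[C@@H](CCO[Si](C)(C)C(C)(C)C)O | intermediate
8 | (3S)-1-[(tert-butyldimethylsilyl)oxy]hex-5-en-3-yl methanesulfonate | C=CC[C@@H](CCO[Si](C)(C)C(C)(C)C)OS(C)(=O)=O | intermediate
9 | tert-butyl{[(3R)-3-hydroperoxyhex-5-en-1-yl]oxy}dimethylsilane | C=CC[C@H](CCO[Si](C)(C)C(C)(C)C)OO | intermediate
10 | tert-butyl({(3R)-3-[(2-methoxypropan-2-yl)peroxy]hex-5-en-1-yl}oxy)dimethylsilane | C=CC[C@H](CCO[Si](C)(C)C(C)(C)C)OOC(C)(C)OC | intermediate
11 | (3R)-3-[(2-methoxypropan-2-yl)peroxy]hex-5-en-1-ol | C=CC[C@H](CCO)OOC(C)(C)OC | intermediate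
12 | (3R)-3-[(2-methoxypropan-2-yl)peroxy]hex-5-enal (not isolated) | C=CC[C@H](CC=O)OOC(C)(C)OC | intermediate
13 | (3R)-3-[(2-methoxypropan-2-yl)peroxy]hex-5-enoic acid | C=CC[C@H](CC(=O)O)OOC(C)(C)OC | intermediate
14 | methyl (3R)-3-[(2-methoxypropan-2-yl)peroxy]hex-5-enoate | C=CC[C@H](CC(=O)OC)OOC(C)(C)OC | intermediate
15 | methyl (3R)-3-[(2-methoxypropan-2-yl)peroxy]-4-(1,2,4-trioxolan-3-yl)butanoate (both epimers at the trioxolane carbon; not isolated) | O1COOC1C[C@H](CC(=O)OC)OOC(C)(C)OC | intermediate
16 | methyl (3R)-3-[(2-methoxypropan-2-yl)peroxy]-5-oxopentanoate | O=CC[C@H](CC(=O)OC)OOC(C)(C)OC | intermediate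
17 | (1-lithio-1-methoxyheptadecyl)diphenylphosphine oxide (not isolated) | [Li]C(CCCCCCCCCCCCCCCC)(OC)P(=O)(c1ccccc1)c1ccccc1 | intermediate
18 | methyl (3R,5S,6S)-6-(diphenylphosphoryl)-5-hydroxy-6-methoxy-3-[(2-methoxypropan-2-yl)peroxy]docosanoate | CCCCCCCCCCCCCCCC[C@](OC)(P(=O)(c1ccccc1)c1ccccc1)[C@@H](O)C[C@H](CC(=O)OC)OOC(C)(C)OC | intermediate
19 | methyl (3R,5S,6S)-6-(diphenylphosphoryl)-3-hydroperoxy-5-hydroxy-6-methoxydocosanoate | CCCCCCCCCCCCCCCC[C@](OC)(P(=O)(c1ccccc1)c1ccccc1)[C@@H](O)C[C@H](CC(=O)OC)OO | intermediate
20 | methyl (3R,5Z)-3-hydroperoxy-6-methoxydocos-5-enoate | CCCCCCCCCCCCCCCC/C(OC)=C/C[C@H](CC(=O)OC)OO | intermediate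
21 | methyl 2-[(3S,4R,6S)-3-hexadecyl-3-methoxy-4-(phenylselanyl)-1,2-dioxan-6-yl]acetate | CCCCCCCCCCCCCCCC[C@@]1(OC)[C@H]([Se]c2ccccc2)C[C@H](CC(=O)OC)OO1 | intermediate
22 | methyl 2-[(3S,4R,6S)-3-hexadecyl-3-methoxy-4-(phenylseleninyl)-1,2-dioxan-6-yl]acetate (either configuration at selenium; not isolated) | CCCCCCCCCCCCCCCC[C@@]1(OC)[C@H]([Se](=O)c2ccccc2)C[C@H](CC(=O)OC)OO1 | intermediate
23 | 6-epi-chondrillin, methyl 2-[(3S,6S)-3-hexadecyl-3-methoxy-3,6-dihydro-1,2-dioxin-6-yl]acetate | CCCCCCCCCCCCCCCC[C@@]1(OC)C=C[C@H](CC(=O)OC)OO1 | target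

Total step count: 14.
Longest linear sequence: 13 steps (steps 2 to 14, from 5); step 1 prepares fragment 4 for the convergent step 10.

Steps most likely to fail

Step 4. Substitution at the secondary, homoallylic carbon may be slow, and elimination of the mesylate to a conjugated diene under the alkaline conditions may take over. The fallback uses a better leaving group at low temperature and a pre-protected peroxide nucleophile. Setting out from 7, Tf2O and 2,6-lutidine in CH2Cl2 at −78 °C would give (3S)-1-[(tert-butyldimethylsilyl)oxy]hex-5-en-3-yl trifluoromethanesulfonate F1. This would be displaced with inversion at 0 °C in THF by the potassium salt (KOtBu) of 2-methoxypropane-2-peroxol F2, itself prepared by ozonolysis of 2,3-dimethylbut-2-ene in methanol. The product is 10, where the route is rejoined; the free hydroperoxide 9 and step 5 are bypassed.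

Step 10. The hindered, strongly basic carbanion 17 may enolise the β-peroxy aldehyde, which then loses the peroxide by β-elimination, or the addition may favour the adducts with the unlike C5/C6 relationship. The fallback replaces the two-stage Horner–Wittig sequence by a direct Wittig olefination with a less basic ylide and moves the hydroperoxide onto a fluoride-labile silyl group.
- Setting out from 14, aqueous acetic acid would give methyl (3R)-3-hydroperoxyhex-5-enoate F3.
- TBSCl and imidazole in DMF would give methyl (3R)-3-[(tert-butyldimethylsilyl)peroxy]hex-5-enoate F4.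
- Ozonolysis in CH2Cl2 containing pyridine at −78 °C (no reductant) would give methyl (3R)-3-[(tert-butyldimethylsilyl)peroxy]-5-oxopentanoate F5.
- (1-Methoxyheptadecyl)triphenylphosphonium bromide F6 would be made in one operation from commercial (methoxymethyl)triphenylphosphonium chloride, NaN(SiMe3)2 and 2.
- F6 would be deprotonated with NaN(SiMe3)2 in THF at −78 °C to (1-methoxyheptadecylidene)triphenylphosphorane F7 and combined with F5.
- Methyl (3R,5Z)-3-[(tert-butyldimethylsilyl)peroxy]-6-methoxydocos-5-enoate F8 would be separated on triethylamine-deactivated silica from methyl (3R,5E)-3-[(tert-butyldimethylsilyl)peroxy]-6-methoxydocos-5-enoate F9.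
- Bu4NF buffered with AcOH in THF at 0 °C would release 20, where the route is rejoined; steps 11 and 12 are bypassed.

Step 13. The free hydroperoxide may be consumed by direct reaction with the selenenyl halide, or traces of acid may trigger a selenium-free, proton-catalysed closure onto the enol ether. The fallback changes the nucleophile from the hydroperoxide to a silyl peroxide. Setting out from 20, Et3SiCl and imidazole in CH2Cl2 at 0 °C would give methyl (3R,5Z)-6-methoxy-3-[(triethylsilyl)peroxy]docos-5-enoate F10. PhSeBr in CH2Cl2 at −78 °C would then activate the enol ether; the silylated peroxide oxygen would close the same ring in the same 6-endo sense, and the silyl group would be lost to bromide. The product is 21, where the route is rejoined.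

Further compounds
F1 | step 4 | (3S)-1-[(tert-butyldimethylsilyl)oxy]hex-5-en-3-yl trifluoromethanesulfonate | C=CC[C@@H](CCO[Si](C)(C)C(C)(C)C)OS(=O)(=O)C(F)(F)F
F2 | step 4 | 2-methoxypropane-2-peroxol | COC(C)(C)OO
F3 | step 10 | methyl (3R)-3-hydroperoxyhex-5-enoate | C=CC[C@H](CC(=O)OC)OO
F4 | step 10 | methyl (3R)-3-[(tert-butyldimethylsilyl)peroxy]hex-5-enoate | C=CC[C@H](CC(=O)OC)OO[Si](C)(C)C(C)(C)C
F5 | step 10 | methyl (3R)-3-[(tert-butyldimethylsilyl)peroxy]-5-oxopentanoate | O=CC[C@H](CC(=O)OC)OO[Si](C)(C)C(C)(C)C
F6 | step 10 | (1-methoxyheptadecyl)triphenylphosphonium bromide | CCCCCCCCCCCCCCCCC(OC)[P+](c1ccccc1)(c1ccccc1)c1ccccc1.[Br-]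
F7 | step 10 | (1-methoxyheptadecylidene)triphenylphosphorane (not isolated) | CCCCCCCCCCCCCCCCC(OC)=P(c1ccccc1)(c1ccccc1)c1ccccc1
F8 | step 10 | methyl (3R,5Z)-3-[(tert-butyldimethylsilyl)peroxy]-6-methoxydocos-5-enoate | CCCCCCCCCCCCCCCC/C(OC)=C/C[C@H](CC(=O)OC)OO[Si](C)(C)C(C)(C)C
F9 | step 10 | methyl (3R,5E)-3-[(tert-butyldimethylsilyl)peroxy]-6-methoxydocos-5-enoate | CCCCCCCCCCCCCCCC/C(OC)=C\C[C@H](CC(=O)OC)OO[Si](C)(C)C(C)(C)C
F10 | step 13 | methyl (3R,5Z)-6-methoxy-3-[(triethylsilyl)peroxy]docos-5-enoate | CCCCCCCCCCCCCCCC/C(OC)=C/C[C@H](CC(=O)OC)OO[Si](CC)(CC)CC
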